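## Structural features

The target is a 2,5-diaryl-3,4-dimethyltetrahydrofuran (ring A, numbered here O1, C2, C3, C4, C5) with a trisubstituted phenol (ring B) on C2 and a 4-hydroxyphenyl group (ring C) on C5. Ring B has a 1,3,4 pattern: C1 is bonded to C2 of ring A, C4 carries the hydroxyl group, and C3 carries a side chain C8H(CH3)–C7H2 that ends in a second 4-hydroxyphenyl group (ring D). Ring A holds four contiguous stereocentres, (2R,3R,4S,5S): the two methyl groups are cis and each aryl group is trans to its neighbouring methyl. The fifth stereocentre, C8 (R), is a benzylic methine flanked by an arene and a methylene, with no functional group next to it. The fragile points are the two benzylic C–O bonds of ring A, which ionise under acid and can be hydrogenolysed, and the three phenols, which are kept masked until the last step. The difficulty is twofold: C8 offers no handle for being set on a finished ring B, and the cis-3,4-dimethyl unit is the less stable arrangement of ring A. The key step uses the fact that in ring B the oxygen at C4 is para to the carbon substituent at C1 and ortho to the side chain at C3. A 2-pyrone-5-carboxylate can supply C1, C2, C5 and C6, and a ketene acetal can supply C3 and C4, so C8 arrives already configured on the acetal.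

## Logic of the disconnections

29 to 28: the three O–CH2Ph bonds are cut. The phenols must be masked against organometallic reagents and acid. Nothing is simplified structurally, but every later step depends on it. The forward step must remove three benzyl groups without breaking the benzylic C–O bonds of ring A.

28 to 27: the O1–C5 bond of ring A is cut. C5 is a benzylic carbon with a para oxygen donor, so it is formed reliably from a cation and its configuration need not be controlled beforehand. Ring A becomes an open chain. The closure must put ring C trans to the C4 methyl and must leave C3 and C4 alone.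

27 to 25 and 4 (through 26): the C5–aryl bond is cut. Ring C is a plain aryl nucleophile and 4 is used a second time. The addition must be faster than enolisation at C4.

25 to 24 to 23: the C5 oxidation level is adjusted and the C4–H bond is traced back to a C4=CH2 alkene. C3 is the only stereocentre close enough to direct the new one. One stereocentre is removed. The hydroboration must add to the face that gives the cis-dimethyl pair.

23 to 22, 21, 20 and 19: the C4 methyl and the methylene carbon (future C5) are removed from C4, which returns to an acyl carbon. This leads back to an aldol adduct. The forward steps must not epimerise C3 or eliminate the C2 oxygen.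

19 to 16 and 17: the C2–C3 bond is cut. The carbon that ring B brings is electrophilic, so C3 must be the nucleophile. An anti aldol is required, because a syn adduct would put ring B cis to the C3 methyl in ring A. Two stereocentres come from an auxiliary, independent of C8. The step needs anti selectivity and the correct enolate face.

16 to 15, 14 and 13: oxidation state and the ring B benzyl ether are adjusted. Full reduction and re-oxidation is chosen over a partial ester reduction for reliability.

13 to 8 and 9: the ring B bonds C2–C3 and C4–C5 are cut. This removes ring B and its substitution pattern in one step and takes C8 off the arene. The forward step must be regioselective and must lose CO2 and silanol cleanly.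

8 to 7 to 6: the two O–Si bonds and the ester are adjusted. The bis-silyl acetal is chosen because a silanol is then the only possible leaving group and the phenol is released directly.

6 to 3 and 4 (through 5): the C7–aryl bond of ring D is cut, with a carboxyl group as the handle. This returns to a symmetrical diacid derivative. The radical coupling must not disturb the neighbouring stereocentre.

3 to 2 to 1: the difference between the two carboxyl arms is removed. In 1 the future C8 lies on a mirror plane, so the stereocentre comes from a desymmetrisation. The catalyst must distinguish two enantiotopic carbonyl groups.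

## Other disconnections considered

Alternative 1: The cut is at the two C–CH3 bonds of C3 and C4, traced back to the C–CH2–S bonds of a thiolane fused to a lactone precursor of ring A.
- Forward key step: a fluoride-generated thiocarbonyl ylide would add to the C=C bond of butenolide A1 on the face away from the aryl group, giving the cis-fused thienofuranone A2. Raney Ni would then unmask the cis-dimethyl lactone A3. Ring B would be added as an aryl-metal reagent before reduction and closure at C2.
- In favour: a suprafacial [3+2] cycloaddition can only give a cis pair. On this point it is better than the chosen plan, where the same relationship rests on an open-chain hydroboration. A3 would be two steps from A1, against six steps from 16 to 24.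
- Against: it solves ring A only. Ring B must enter as a nucleophile, so C8 would have to be made on a preformed arene. Raney Ni also hydrogenolyses aryl benzyl ethers and benzylic lactone C–O bonds. The γ-hydrogen of A1 is acidic, which puts its configuration at risk under fluoride.
- Comparison: structurally stronger for ring A and weaker for C8. Mechanistically a pericyclic step replaces an auxiliary-controlled aldol plus a substrate-controlled hydroboration. The total step count would not fall, because an asymmetric route to C8 and to A1 must be added.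

Alternative 2: The cut is at C2–C3 and C4–C5. C3, C4 and both methyl groups come from cis-but-2-ene A6, and O1 is inserted later.
- Forward key step: amide A4, activated with Tf2O and 2,4,6-collidine, would give an aryl keteniminium ion that adds to A6. Hydrolysis gives cyclobutanone A5, and a Baeyer–Villiger oxidation with migration of the aryl-bearing carbon gives the same lactone A3.
- In favour: the alkene geometry is carried into the ring, and the aryl group can settle trans to its neighbour by enolisation of A5. A3 would be three steps from A4. In step economy for ring A it is the equal of alternative 1 and better than the chosen plan.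
- Against: the absolute configuration depends on a stereocentre of the amine that is remote from the bond-forming carbons. The addition to an unactivated 1,2-disubstituted alkene may be stepwise, so facial selectivity and retention of the cis geometry are both uncertain. The electron-rich ring is exposed to Tf2O and to a peracid. Ring B must again be a nucleophile.
- Comparison: best step count for ring A, weakest absolute control, and C8 is left unsolved.

Alternative 3: The cut is at C3–C4, after O1–C2 has been traced back to an intermolecular bromoetherification.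
- Forward key step: in bromo ether A7, Bu3SnH with AIBN would turn C3 into a radical that adds 5-exo-trig to the vinyl group on C5. This closes ring A and leaves a primary radical that is reduced to the C4 methyl, giving A8, which is identical with 28.
- In favour: it is the most convergent plan and ends at the same compound as the chosen route, so the last step is shared. The conditions are neutral. The chair-like Beckwith–Houk transition state predicts the required 2,3-trans, 3,4-cis, 4,5-trans product. In direction of stereocontrol it is the equal of the chosen plan, and in step count for ring A it is better.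
- Against: each of the three preferences is modest and they multiply. C2 must be set in a bromoetherification that passes through an open benzylic cation. Direct reduction of the radical competes, and tin residues must be removed. The ring B half still needs C8 on a finished arene.
- Comparison: shortest for ring A, least reliable in stereocontrol, and no answer to C8.

Key step: step 6

Notation: ArBD stands for the 4-(benzyloxy)-3-[(2R)-1-[4-(benzyloxy)phenyl]propan-2-yl]phenyl group (ring B with its side chain and ring D).

Assumption: (DHQ)2AQN is taken to open 1 to the R hemiester 2; if the sense is the opposite, the pseudoenantiomeric (DHQD)2AQN is used with no other change.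

## Route

Step 1
Reactants: 1 3-methylglutaric anhydride (4-methyloxane-2,6-dione)
Product: 2 (3R)-5-methoxy-3-methyl-5-oxopentanoic acid
Conditions: MeOH (10 equiv), (DHQ)2AQN (10 mol%), Et2O, −40 °C
Reagents that add atoms: methanol CO
Why: Cinchona-alkaloid-catalysed desymmetrising methanolysis of a meso anhydride; the quinuclidine nitrogen acts as a general base and directs MeOH to one of the two enantiotopic carbonyl groups, which fixes the centre that becomes C8.

Step 2
Reactants: 2 (3R)-5-methoxy-3-methyl-5-oxopentanoic acid
Product: 3 1-(1,3-dioxoisoindolin-2-yl) 5-methyl (3S)-3-methylpentanedioate (same spatial arrangement as 2; the descriptor changes because the N-oxy ester arm now outranks the methyl ester arm)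
Conditions: N-hydroxyphthalimide, DIC, DMAP (5 mol%), CH2Cl2, rt
Reagents that add atoms: N-hydroxyphthalimide O=C1c2ccccc2C(=O)N1O
Why: Carbodiimide (Steglich-type) esterification gives the redox-active ester; the stereocentre is β to the activated carbonyl and cannot enolise.

Step 3
Reactants: 3 1-(1,3-dioxoisoindolin-2-yl) 5-methyl (3S)-3-methylpentanedioate; 4 1-(benzyloxy)-4-bromobenzene
Product: 6 methyl (3R)-4-[4-(benzyloxy)phenyl]-3-methylbutanoate, via [4-(benzyloxy)phenyl]zinc chloride 5 (not isolated)
Conditions: 4, Mg, LiCl, ZnCl2, THF, rt; then 3, NiCl2·glyme (20 mol%), 4,4′-di-tert-butyl-2,2′-bipyridine (40 mol%), THF/DMF, rt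
Reagents that add atoms: none
Why: Nickel-catalysed decarboxylative cross-coupling of a redox-active ester with an arylzinc reagent; single-electron reduction of 3 releases CO2 and a primary radical at C7, which is captured by aryl-nickel and coupled. The stereocentre is next to the radical carbon, not at it, and is untouched.

Step 4
Reactants: 6 methyl (3R)-4-[4-(benzyloxy)phenyl]-3-methylbutanoate
Product: 7 (3R)-4-[4-(benzyloxy)phenyl]-3-methylbutanoic acid
Conditions: LiOH·H2O, THF/MeOH/H2O, rt; then 1 M HCl
Reagents that add atoms: lithium hydroxide [Li+].[OH-]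
Why: Ester saponification by acyl–oxygen cleavage; the β-stereocentre has no acidic hydrogen and the aryl benzyl ether is stable to hydroxide.

Step 5
Reactants: 7 (3R)-4-[4-(benzyloxy)phenyl]-3-methylbutanoic acid
Product: 8 (3R)-4-[4-(benzyloxy)phenyl]-3-methyl-1,1-bis(trimethylsilyloxy)but-1-ene
Conditions: LiN(iPr)2 (2.2 equiv), THF, −78 → 0 °C; Me3SiCl (2.5 equiv), −78 °C → rt; pentane, filtration under argon, used crude
Reagents that add atoms: chlorotrimethylsilane C[Si](C)(C)Cl
Why: Double deprotonation of the acid gives the enediolate, which is silylated on both oxygens (Ainsworth-type preparation of a bis-silyl ketene acetal); the stereocentre is β to the carboxyl carbon and is not deprotonated.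

Step 6
Reactants: 8 (3R)-4-[4-(benzyloxy)phenyl]-3-methyl-1,1-bis(trimethylsilyloxy)but-1-ene; 9 methyl coumalate (methyl 2-oxo-2H-pyran-5-carboxylate)
Product: 13 methyl 3-[(2R)-1-[4-(benzyloxy)phenyl]propan-2-yl]-4-hydroxybenzoate, via bridged lactone 10 (not isolated), via cyclohexadiene silyl ketal 11 (not isolated), via aryl trimethylsilyl ether 12 (not isolated)
Conditions: 9 (1.0 equiv), 8 (1.5 equiv), toluene, 110 °C, sealed vessel; then 1 M HCl, THF, rt
Reagents that add atoms: none
Why: The electron-rich C=C bond of 8 (HOMO raised by two silyloxy groups) and the pyrone diene of 9 (LUMO lowered by the lactone carbonyl and the C5 ester) combine in an inverse-electron-demand [4+2] cycloaddition, in which C6 of the pyrone is joined to the β-carbon of 8 (the one bearing the side chain) and C3 of the pyrone to the acetal carbon, giving the bridged lactone 10. Cycloreversion of 10 expels CO2 to give the cyclohexadiene 11, 1,2-elimination of Me3SiOH aromatises the ring to 12, and dilute acid removes the remaining silyl group to give 13. The closest known reaction type is the Diels–Alder/decarboxylation sequence of 2-pyrone-5-carboxylates with ketene acetals that gives 4-alkoxybenzoates; the O,O-bis-silyl acetal is used so that a silanol is the only possible leaving group and the oxygen appears as the free phenol. Ring B is closed in the intermolecular cycloaddition itself, by formation of its C2–C3 and C4–C5 bonds, with the other four ring carbons supplied by 9. No new stereocentre survives: the sp3 centres of 10 and 11 are destroyed on aromatisation, so endo/exo and facial selectivity do not matter, and C8, which is allylic to the acetal and has no acidic hydrogen, is carried through unchanged. The selectivity that matters is regiochemical (carboxylate para to the oxygen, side chain ortho to it), and it follows from the polarisation of both partners: C6 of 9 is the terminus of the conjugated ester and lactone system and the most electrophilic carbon, and the β-carbon of 8 is the most nucleophilic. Ring closure is favoured over an open-chain Michael adduct by a non-polar solvent and the absence of Lewis acid or fluoride, and a stepwise zwitterion would still be expected to collapse to 10.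

Step 7
Reactants: 13 methyl 3-[(2R)-1-[4-(benzyloxy)phenyl]propan-2-yl]-4-hydroxybenzoate
Product: 14 methyl 4-(benzyloxy)-3-[(2R)-1-[4-(benzyloxy)phenyl]propan-2-yl]benzoate
Conditions: BnBr, K2CO3, DMF, rt
Reagents that add atoms: benzyl bromide BrCc1ccccc1
Why: Williamson O-alkylation of the phenoxide; the ester and C8 are inert to carbonate.

Step 8
Reactants: 14 methyl 4-(benzyloxy)-3-[(2R)-1-[4-(benzyloxy)phenyl]propan-2-yl]benzoate
Product: 15 (ArBD)methanol, {4-(benzyloxy)-3-[(2R)-1-[4-(benzyloxy)phenyl]propan-2-yl]phenyl}methanol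
Conditions: LiAlH4, THF, 0 °C
Reagents that add atoms: none
Why: Hydride reduction of the benzoate to the benzylic alcohol; full reduction followed by re-oxidation avoids the uneven stopping of a partial reduction of an electron-rich benzoate.

Step 9
Reactants: 15 (ArBD)methanol
Product: 16 ArBD-carbaldehyde, 4-(benzyloxy)-3-[(2R)-1-[4-(benzyloxy)phenyl]propan-2-yl]benzaldehyde
Conditions: MnO2 (activated, 10 equiv), CH2Cl2, rt
Reagents that add atoms: none
Why: MnO2 oxidises benzylic alcohols selectively and stops at the aldehyde.

Step 10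
Reactants: 16 ArBD-carbaldehyde; 17 (4R)-4-benzyl-3-propanoyl-1,3-oxazolidin-2-one
Product: 19 (4R)-4-benzyl-3-[(2S,3R)-3-(ArBD)-3-hydroxy-2-methylpropanoyl]-1,3-oxazolidin-2-one, via trimethylsilyl ether 18 (not isolated)
Conditions: 17 (1.3 equiv), MgCl2 (20 mol%), Et3N, Me3SiCl, EtOAc, rt; then CF3CO2H (cat.), MeOH
Reagents that add atoms: none
Why: Magnesium-halide-catalysed anti-selective Evans aldol: the chelated Z-magnesium enolate of 17 adds to the non-enolisable aldehyde through a boat-like transition state on the enolate face away from the benzyl group (the same facial sense as imide alkylation), which sets C3 and C2 as the anti (2S,3R) pair while Me3SiCl traps the aldolate and turns the catalyst over. The anti adduct is the one that places ring B trans to the C3 methyl in ring A. Diastereomers that stem from the minor enantiomer at C8 are removed here by crystallisation or chromatography.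

Step 11
Reactants: 19 (4R)-4-benzyl-3-[(2S,3R)-3-(ArBD)-3-hydroxy-2-methylpropanoyl]-1,3-oxazolidin-2-one
Product: 20 (2S,3R)-3-(ArBD)-3-hydroxy-N-methoxy-N,2-dimethylpropanamide
Conditions: MeNH(OMe)·HCl, AlMe3, THF/CH2Cl2, −20 → 0 °C
Reagents that add atoms: N,O-dimethylhydroxylamine hydrochloride CNOC.Cl
Why: Aluminium-amide transamination of the imide, assisted by the free β-hydroxyl group, gives the Weinreb amide and releases the auxiliary; these Lewis-acidic conditions do not epimerise the α-centre.

Step 12
Reactants: 20 (2S,3R)-3-(ArBD)-3-hydroxy-N-methoxy-N,2-dimethylpropanamide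
Product: 21 (2S,3R)-3-(ArBD)-3-[(tert-butyldimethylsilyl)oxy]-N-methoxy-N,2-dimethylpropanamide
Conditions: tBuMe2SiOTf, 2,6-lutidine, CH2Cl2, −78 → 0 °C
Reagents that add atoms: tert-butyldimethylsilyl triflate CC(C)(C)[Si](C)(C)OS(=O)(=O)C(F)(F)F
Why: Silylation of the hindered benzylic alcohol; the ether blocks retro-aldol cleavage and alkoxide chemistry in the organometallic steps that follow.

Step 13
Reactants: 21 (2S,3R)-3-(ArBD)-3-[(tert-butyldimethylsilyl)oxy]-N-methoxy-N,2-dimethylpropanamide
Product: 22 (3S,4R)-4-(ArBD)-4-[(tert-butyldimethylsilyl)oxy]-3-methylbutan-2-one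
Conditions: MeMgBr, THF, 0 °C
Reagents that add atoms: methylmagnesium bromide C[Mg]Br
Why: Weinreb ketone synthesis; the chelated tetrahedral intermediate survives until work-up, so addition stops at the methyl ketone.

Step 14
Reactants: 22 (3S,4R)-4-(ArBD)-4-[(tert-butyldimethylsilyl)oxy]-3-methylbutan-2-one
Product: 23 tert-butyl{[(1R,2R)-1-(ArBD)-2,3-dimethylbut-3-en-1-yl]oxy}dimethylsilane
Conditions: Cp2TiMe2 (3 equiv), toluene, 65 °C, dark
Reagents that add atoms: dimethyltitanocene C[Ti](C)(C1C=CC=C1)C1C=CC=C1
Why: Petasis methylenation; the titanium methylidene formed on warming converts the ketone into the 1,1-disubstituted alkene under non-basic conditions, which protects the enolisable C3 centre and the β-silyloxy group.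

Step 15
Reactants: 23 tert-butyl{[(1R,2R)-1-(ArBD)-2,3-dimethylbut-3-en-1-yl]oxy}dimethylsilane
Product: 24 (2S,3R,4R)-4-(ArBD)-4-[(tert-butyldimethylsilyl)oxy]-2,3-dimethylbutan-1-ol
Conditions: 9-BBN, THF, 0 °C → rt; then NaOH, H2O2, 0 °C
Reagents that add atoms: hydrogen peroxide OO
Why: Substrate-controlled hydroboration–oxidation of a 1,1-disubstituted alkene; in the reactive conformer the C3 hydrogen eclipses the double bond and the bulky borane adds to the face opposite the CH(OSi)aryl group, on the side of the C3 methyl. This sets C4 and should give the 3,4-anti chain, which is the cis-dimethyl pair of ring A.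

Step 16
Reactants: 24 (2S,3R,4R)-4-(ArBD)-4-[(tert-butyldimethylsilyl)oxy]-2,3-dimethylbutan-1-ol
Product: 25 (2S,3R,4R)-4-(ArBD)-4-[(tert-butyldimethylsilyl)oxy]-2,3-dimethylbutanal
Conditions: Dess–Martin periodinane, NaHCO3, CH2Cl2, 0 °C → rt; used at once
Reagents that add atoms: none
Why: Buffered hypervalent-iodine oxidation of the primary alcohol stops at the aldehyde and is mild enough to leave the α-centre (C4) unepimerised.

Step 17
Reactants: 25 (2S,3R,4R)-4-(ArBD)-4-[(tert-butyldimethylsilyl)oxy]-2,3-dimethylbutanal; 4 1-(benzyloxy)-4-bromobenzene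
Product: 27 (1RS,2S,3R,4R)-1-[4-(benzyloxy)phenyl]-4-(ArBD)-4-[(tert-butyldimethylsilyl)oxy]-2,3-dimethylbutan-1-ol as both C1 epimers, via [4-(benzyloxy)phenyl]magnesium bromide 26 (not isolated)
Conditions: 4, Mg, THF, reflux; then 25, THF, −78 °C
Reagents that add atoms: none
Why: Grignard addition to the aldehyde attaches ring C and creates the C5 carbinol; its configuration is not controlled and need not be, because C5 is ionised in the next step.

Step 18
Reactants: 27 (1RS,2S,3R,4R)-1-[4-(benzyloxy)phenyl]-4-(ArBD)-4-[(tert-butyldimethylsilyl)oxy]-2,3-dimethylbutan-1-ol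
Product: 28 (2R,3R,4S,5S)-2-(ArBD)-5-[4-(benzyloxy)phenyl]-3,4-dimethyloxolane
Conditions: TsOH·H2O (10 mol%), CH2Cl2, 0 °C → rt
Reagents that add atoms: none
Why: Acid-promoted SN1 cycloetherification; ionisation of the C5 carbinol gives a cation stabilised by the para-benzyloxy group, which is captured by the C2 oxygen with loss of the silyl group as the silanol, closing ring A at the O1–C5 bond. Ring C should end trans to the C4 methyl because that approach avoids eclipsing in the envelope transition state and because both benzylic C–O bonds can re-ionise, so the isomer with each aryl trans to its neighbouring methyl accumulates.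

Step 19
Reactants: 28 (2R,3R,4S,5S)-2-(ArBD)-5-[4-(benzyloxy)phenyl]-3,4-dimethyloxolane
Product: 29 (2R,3R,4S,5S)-2-{4-hydroxy-3-[(2R)-1-(4-hydroxyphenyl)propan-2-yl]phenyl}-5-(4-hydroxyphenyl)-3,4-dimethyloxolane
Conditions: H2 (1 atm), 10% Pd/C, EtOAc, rt
Reagents that add atoms: none
Why: Hydrogenolysis of three aryl benzyl ethers on palladium; under neutral conditions these are cleaved much faster than the dialkyl benzylic C–O bonds of ring A, and the reaction is stopped when the third benzyl group is gone.

## Compound list

1 | 3-methylglutaric anhydride | CC1CC(=O)OC(=O)C1 | starting material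
2 | (3R)-5-methoxy-3-methyl-5-oxopentanoic acid | COC(=O)C[C@H](C)CC(=O)O | intermediate
3 | 1-(1,3-dioxoisoindolin-2-yl) 5-methyl (3S)-3-methylpentanedioate | COC(=O)C[C@H](C)CC(=O)ON1C(=O)c2ccccc2C1=O | intermediate
4 | 1-(benzyloxy)-4-bromobenzene | Brc1ccc(OCc2ccccc2)cc1 | starting material
5 | [4-(benzyloxy)phenyl]zinc chloride (not isolated) | Cl[Zn]c1ccc(OCc2ccccc2)cc1 | intermediate
6 | methyl (3R)-4-[4-(benzyloxy)phenyl]-3-methylbutanoate | COC(=O)C[C@H](C)Cc1ccc(OCc2ccccc2)cc1 | intermediate
7 | (3R)-4-[4-(benzyloxy)phenyl]-3-methylbutanoic acid | OC(=O)C[C@H](C)Cc1ccc(OCc2ccccc2)cc1 | intermediate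
8 | (3R)-4-[4-(benzyloxy)phenyl]-3-methyl-1,1-bis(trimethylsilyloxy)but-1-ene | C[Si](C)(C)OC(O[Si](C)(C)C)=C[C@H](C)Cc1ccc(OCc2ccccc2)cc1 | intermediate
9 | methyl coumalate | COC(=O)C1=COC(=O)C=C1 | starting material
10 | methyl 7-[(2R)-1-[4-(benzyloxy)phenyl]propan-2-yl]-3-oxo-8,8-bis(trimethylsilyloxy)-2-oxabicyclo[2.2.2]oct-5-ene-6-carboxylate (not isolated; mixture at the new ring carbons) | COC(=O)C1=CC2C(=O)OC1C([C@H](C)Cc1ccc(OCc3ccccc3)cc1)C2(O[Si](C)(C)C)O[Si](C)(C)C | intermediate
11 | methyl 3-[(2R)-1-[4-(benzyloxy)phenyl]propan-2-yl]-4,4-bis(trimethylsilyloxy)cyclohexa-1,5-diene-1-carboxylate (not isolated; mixture at ring C3) | COC(=O)C1=CC([C@H](C)Cc2ccc(OCc3ccccc3)cc2)C(O[Si](C)(C)C)(O[Si](C)(C)C)C=C1 | intermediate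
12 | methyl 3-[(2R)-1-[4-(benzyloxy)phenyl]propan-2-yl]-4-(trimethylsilyloxy)benzoate (not isolated) | COC(=O)c1ccc(O[Si](C)(C)C)c([C@H](C)Cc2ccc(OCc3ccccc3)cc2)c1 | intermediate
13 | methyl 3-[(2R)-1-[4-(benzyloxy)phenyl]propan-2-yl]-4-hydroxybenzoate | COC(=O)c1ccc(O)c([C@H](C)Cc2ccc(OCc3ccccc3)cc2)c1 | intermediate
14 | methyl 4-(benzyloxy)-3-[(2R)-1-[4-(benzyloxy)phenyl]propan-2-yl]benzoate | COC(=O)c1ccc(OCc2ccccc2)c([C@H](C)Cc2ccc(OCc3ccccc3)cc2)c1 | intermediate
15 | {4-(benzyloxy)-3-[(2R)-1-[4-(benzyloxy)phenyl]propan-2-yl]phenyl}methanol | OCc1ccc(OCc2ccccc2)c([C@H](C)Cc2ccc(OCc3ccccc3)cc2)c1 | intermediate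
16 | 4-(benzyloxy)-3-[(2R)-1-[4-(benzyloxy)phenyl]propan-2-yl]benzaldehyde | O=Cc1ccc(OCc2ccccc2)c([C@H](C)Cc2ccc(OCc3ccccc3)cc2)c1 | intermediate
17 | (4R)-4-benzyl-3-propanoyl-1,3-oxazolidin-2-one | CCC(=O)N1[C@H](Cc2ccccc2)COC1=O | starting material
18 | (4R)-4-benzyl-3-[(2S,3R)-3-(ArBD)-2-methyl-3-(trimethylsilyloxy)propanoyl]-1,3-oxazolidin-2-one (not isolated) | C[C@@H]([C@@H](O[Si](C)(C)C)c1ccc(OCc2ccccc2)c([C@H](C)Cc2ccc(OCc3ccccc3)cc2)c1)C(=O)N1[C@H](Cc2ccccc2)COC1=O | intermediate
19 | (4R)-4-benzyl-3-[(2S,3R)-3-(ArBD)-3-hydroxy-2-methylpropanoyl]-1,3-oxazolidin-2-one | C[C@@H]([C@@H](O)c1ccc(OCc2ccccc2)c([C@H](C)Cc2ccc(OCc3ccccc3)cc2)c1)C(=O)N1[C@H](Cc2ccccc2)COC1=O | intermediate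
20 | (2S,3R)-3-(ArBD)-3-hydroxy-N-methoxy-N,2-dimethylpropanamide | C[C@@H]([C@@H](O)c1ccc(OCc2ccccc2)c([C@H](C)Cc2ccc(OCc3ccccc3)cc2)c1)C(=O)N(C)OC | intermediate
21 | (2S,3R)-3-(ArBD)-3-[(tert-butyldimethylsilyl)oxy]-N-methoxy-N,2-dimethylpropanamide | C[C@@H]([C@@H](O[Si](C)(C)C(C)(C)C)c1ccc(OCc2ccccc2)c([C@H](C)Cc2ccc(OCc3ccccc3)cc2)c1)C(=O)N(C)OC | intermediate
22 | (3S,4R)-4-(ArBD)-4-[(tert-butyldimethylsilyl)oxy]-3-methylbutan-2-one | C[C@@H]([C@@H](O[Si](C)(C)C(C)(C)C)c1ccc(OCc2ccccc2)c([C@H](C)Cc2ccc(OCc3ccccc3)cc2)c1)C(C)=O | intermediate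
23 | tert-butyl{[(1R,2R)-1-(ArBD)-2,3-dimethylbut-3-en-1-yl]oxy}dimethylsilane | C[C@@H]([C@@H](O[Si](C)(C)C(C)(C)C)c1ccc(OCc2ccccc2)c([C@H](C)Cc2ccc(OCc3ccccc3)cc2)c1)C(C)=C | intermediate
24 | (2S,3R,4R)-4-(ArBD)-4-[(tert-butyldimethylsilyl)oxy]-2,3-dimethylbutan-1-ol | C[C@@H]([C@@H](O[Si](C)(C)C(C)(C)C)c1ccc(OCc2ccccc2)c([C@H](C)Cc2ccc(OCc3ccccc3)cc2)c1)[C@H](C)CO | intermediate
25 | (2S,3R,4R)-4-(ArBD)-4-[(tert-butyldimethylsilyl)oxy]-2,3-dimethylbutanal | C[C@@H]([C@@H](O[Si](C)(C)C(C)(C)C)c1ccc(OCc2ccccc2)c([C@H](C)Cc2ccc(OCc3ccccc3)cc2)c1)[C@H](C)C=O | intermediate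
26 | [4-(benzyloxy)phenyl]magnesium bromide (not isolated) | Br[Mg]c1ccc(OCc2ccccc2)cc1 | intermediate
27 | (1RS,2S,3R,4R)-1-[4-(benzyloxy)phenyl]-4-(ArBD)-4-[(tert-butyldimethylsilyl)oxy]-2,3-dimethylbutan-1-ol (both C1 epimers) | C[C@@H]([C@@H](O[Si](C)(C)C(C)(C)C)c1ccc(OCc2ccccc2)c([C@H](C)Cc2ccc(OCc3ccccc3)cc2)c1)[C@H](C)C(O)c1ccc(OCc2ccccc2)cc1 | intermediate
28 | (2R,3R,4S,5S)-2-(ArBD)-5-[4-(benzyloxy)phenyl]-3,4-dimethyloxolane | C[C@@H]1[C@H](C)[C@@H](c2ccc(OCc3ccccc3)cc2)O[C@H]1c1ccc(OCc2ccccc2)c([C@H](C)Cc2ccc(OCc3ccccc3)cc2)c1 | intermediate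
29 | (2R,3R,4S,5S)-2-{4-hydroxy-3-[(2R)-1-(4-hydroxyphenyl)propan-2-yl]phenyl}-5-(4-hydroxyphenyl)-3,4-dimethyloxolane (CNP0232576.1) | C[C@@H]1[C@H](C)[C@@H](c2ccc(O)cc2)O[C@H]1c1ccc(O)c([C@H](C)Cc2ccc(O)cc2)c1 | target

## Step count and uncertain steps

Total step count: 19. Longest linear sequence: 19 steps (1 to 29); 4, 9 and 17 are purchased.

Step 6 (key step). The silyl ketene acetal may act as a Mukaiyama–Michael donor at C6 of 9 without closing the second bond; silyl transfer and electrocyclic opening of the pyran would then drain material into open-chain dienoates. Hydrolysis of 8 by traces of water returns 7, and extrusion of CO2 may be incomplete at 110 °C. The fallback builds ring B by a normal-demand Diels–Alder reaction with the side chain on the diene; it sets out from 7 and comes back at 12. Acid 7 with MeLi (2.2 equiv) gives the methyl ketone (4R)-5-[4-(benzyloxy)phenyl]-4-methylpentan-2-one F1. α-Methylenation at the more substituted α-carbon with paraformaldehyde and iPr2NH·CF3CO2H gives the enone (4R)-5-[4-(benzyloxy)phenyl]-4-methyl-3-methylidenepentan-2-one F2. Me3SiOTf and Et3N give the diene {[(4R)-5-[4-(benzyloxy)phenyl]-4-methyl-3-methylidenepent-1-en-2-yl]oxy}trimethylsilane F3. Heating F3 with methyl propiolate in toluene gives the "para" adduct methyl 5-[(2R)-1-[4-(benzyloxy)phenyl]propan-2-yl]-4-(trimethylsilyloxy)cyclohexa-1,4-diene-1-carboxylate F4. DDQ dehydrogenates F4 to 12, which is desilylated to 13 as in step 6.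

Step 15. The borane may add with poor facial selectivity, or with the opposite sense if the silyloxy-bearing group does not behave as the large substituent; C4 would then be set wrongly and the error would only show after ring closure. The fallback sets C4 by cyclic control; it sets out from 22 and comes back at 28. Ketone 22 with KN(SiMe3)2 and PhNTf2 gives the enol triflate (3S,4R)-4-(ArBD)-4-[(tert-butyldimethylsilyl)oxy]-3-methylbut-1-en-2-yl trifluoromethanesulfonate F5. Carbonylation with Pd(OAc)2, PPh3, CO, MeOH and Et3N gives methyl (3R,4R)-4-(ArBD)-4-[(tert-butyldimethylsilyl)oxy]-3-methyl-2-methylidenebutanoate F6. Bu4NF removes the silyl group and the alkoxide closes to (4R,5R)-5-(ArBD)-4-methyl-3-methylideneoxolan-2-one F7. Homogeneous hydrogenation with H2 and RhCl(PPh3)3 should deliver hydrogen to the face opposite the neighbouring methyl and give (3S,4R,5R)-5-(ArBD)-3,4-dimethyloxolan-2-one F8. iBu2AlH at −78 °C gives the lactol (3S,4R,5R)-5-(ArBD)-3,4-dimethyloxolan-2-ol F9. The Grignard reagent 26 (excess) opens F9 to (2S,3R,4R)-1-[4-(benzyloxy)phenyl]-4-(ArBD)-2,3-dimethylbutane-1,4-diol F10, which is cyclised with TsOH to 28.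

Step 18. The benzylic cation may lose a β-proton and be re-protonated, which would scramble C3 and C4 toward the all-trans isomer; equilibration at C2 and C5 may also stop short, leaving a cis aryl–methyl pair. The fallback replaces Brønsted-acid equilibration by a base-buffered closure; it sets out from 27 and comes back at 28. Bu4NF gives (2S,3R,4R)-1-[4-(benzyloxy)phenyl]-4-(ArBD)-2,3-dimethylbutane-1,4-diol F11. MsCl and Et3N in CH2Cl2 at −20 °C sulfonylate a benzylic hydroxyl group; the mesylate ionises at once and the remaining hydroxyl closes ring A with no free acid present.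

Step 19. Hydrogenolysis may go on to the benzylic C–O bonds of ring A (ring opening), or stop before the hindered ring B benzyl ether is cleaved. The fallback replaces reduction by nucleophilic dealkylation; it sets out from 28 and comes back at 29, and no new compound is made (entry F0). NaSEt in DMF at 110 °C attacks the benzyl CH2 groups by SN2 and releases the three phenoxides; the ring A carbons are secondary dialkyl-ether carbons and should not be attacked.

## Further compounds

F1 | step 6 | (4R)-5-[4-(benzyloxy)phenyl]-4-methylpentan-2-one | CC(=O)C[C@H](C)Cc1ccc(OCc2ccccc2)cc1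
F2 | step 6 | (4R)-5-[4-(benzyloxy)phenyl]-4-methyl-3-methylidenepentan-2-one | CC(=O)C(=C)[C@H](C)Cc1ccc(OCc2ccccc2)cc1
F3 | step 6 | {[(4R)-5-[4-(benzyloxy)phenyl]-4-methyl-3-methylidenepent-1-en-2-yl]oxy}trimethylsilane | C=C(O[Si](C)(C)C)C(=C)[C@H](C)Cc1ccc(OCc2ccccc2)cc1
F4 | step 6 | methyl 5-[(2R)-1-[4-(benzyloxy)phenyl]propan-2-yl]-4-(trimethylsilyloxy)cyclohexa-1,4-diene-1-carboxylate | COC(=O)C1=CCC(O[Si](C)(C)C)=C(C1)[C@H](C)Cc1ccc(OCc2ccccc2)cc1
F5 | step 15 | (3S,4R)-4-(ArBD)-4-[(tert-butyldimethylsilyl)oxy]-3-methylbut-1-en-2-yl trifluoromethanesulfonate | C[C@@H]([C@@H](O[Si](C)(C)C(C)(C)C)c1ccc(OCc2ccccc2)c([C@H](C)Cc2ccc(OCc3ccccc3)cc2)c1)C(=C)OS(=O)(=O)C(F)(F)F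
F6 | step 15 | methyl (3R,4R)-4-(ArBD)-4-[(tert-butyldimethylsilyl)oxy]-3-methyl-2-methylidenebutanoate | C[C@@H]([C@@H](O[Si](C)(C)C(C)(C)C)c1ccc(OCc2ccccc2)c([C@H](C)Cc2ccc(OCc3ccccc3)cc2)c1)C(=C)C(=O)OC
F7 | step 15 | (4R,5R)-5-(ArBD)-4-methyl-3-methylideneoxolan-2-one | C[C@@H]1C(=C)C(=O)O[C@H]1c1ccc(OCc2ccccc2)c([C@H](C)Cc2ccc(OCc3ccccc3)cc2)c1
F8 | step 15 | (3S,4R,5R)-5-(ArBD)-3,4-dimethyloxolan-2-one | C[C@@H]1[C@H](C)C(=O)O[C@H]1c1ccc(OCc2ccccc2)c([C@H](C)Cc2ccc(OCc3ccccc3)cc2)c1
F9 | step 15 | (3S,4R,5R)-5-(ArBD)-3,4-dimethyloxolan-2-ol (both anomers) | C[C@@H]1[C@H](C)C(O)O[C@H]1c1ccc(OCc2ccccc2)c([C@H](C)Cc2ccc(OCc3ccccc3)cc2)c1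
F10 | step 15 | (2S,3R,4R)-1-[4-(benzyloxy)phenyl]-4-(ArBD)-2,3-dimethylbutane-1,4-diol (both C1 epimers) | C[C@@H]([C@@H](O)c1ccc(OCc2ccccc2)c([C@H](C)Cc2ccc(OCc3ccccc3)cc2)c1)[C@H](C)C(O)c1ccc(OCc2ccccc2)cc1
F11 | step 18 | (2S,3R,4R)-1-[4-(benzyloxy)phenyl]-4-(ArBD)-2,3-dimethylbutane-1,4-diol (both C1 epimers; same compound as F10) | C[C@@H]([C@@H](O)c1ccc(OCc2ccccc2)c([C@H](C)Cc2ccc(OCc3ccccc3)cc2)c1)[C@H](C)C(O)c1ccc(OCc2ccccc2)cc1
F0 | step 19 | none | none
A1 | alternative 1 | (5S)-5-[4-(benzyloxy)phenyl]furan-2(5H)-one | O=C1C=C[C@@H](c2ccc(OCc3ccccc3)cc2)O1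
A2 | alternative 1 | (3S,3aS,6aR)-3-[4-(benzyloxy)phenyl]tetrahydro-1H,3H-thieno[3,4-c]furan-1-one (cis-fused, aryl on the face opposite the thiolane ring) | C1[C@@H]2[C@H](CS1)[C@@H](c3ccc(OCc4ccccc4)cc3)OC2=O
A3 | alternative 1 | (3R,4S,5S)-5-[4-(benzyloxy)phenyl]-3,4-dimethyloxolan-2-one | C[C@@H]1[C@H](C)[C@@H](c2ccc(OCc3ccccc3)cc2)OC1=O
A4 | alternative 2 | 2-[4-(benzyloxy)phenyl]-1-(trans-2,5-dimethylpyrrolidin-1-yl)ethan-1-one (the enantiomer whose facial sense gives A5; hand of the amine not drawn) | CC1CCC(C)N1C(=O)Cc1ccc(OCc2ccccc2)cc1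
A5 | alternative 2 | (2S,3S,4R)-2-[4-(benzyloxy)phenyl]-3,4-dimethylcyclobutan-1-one | C[C@@H]1[C@H](C)[C@@H](c2ccc(OCc3ccccc3)cc2)C1=O
A6 | alternative 2 | cis-but-2-ene | C/C=C\C
A7 | alternative 3 | 1-(benzyloxy)-4-[(1S)-1-{[(1S)-1-(ArBD)-2-bromopropyl]oxy}prop-2-en-1-yl]benzene (both epimers at the bromide carbon) | C=C[C@@H](c1ccc(OCc2ccccc2)cc1)O[C@H](C(C)Br)c1ccc(OCc2ccccc2)c([C@H](C)Cc2ccc(OCc3ccccc3)cc2)c1
A8 | alternative 3 | (2R,3R,4S,5S)-2-(ArBD)-5-[4-(benzyloxy)phenyl]-3,4-dimethyloxolane (identical with 28) | C[C@@H]1[C@H](C)[C@@H](c2ccc(OCc3ccccc3)cc2)O[C@H]1c1ccc(OCc2ccccc2)c([C@H](C)Cc2ccc(OCc3ccccc3)cc2)c1
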